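**Plan**

1. Retrosynthetic cuts, in order: the O15 protecting group; C9–C11 (side chain off a C9 enol triflate); the ester C–O bonds at C2, C6 and C7 and the C7–O bond, back to a trans-decalin 2,6,9-trione with a C7=C8 double bond; C2–C3 and C4–C5 together, which takes isobutene out of ring A; C10–C1 (an allyl group on ring B).
2. Enabling feature: C2 (oxygenated) and C5 (alpha to the oxygenated C6) are 1,4-related through C1 and the quaternary C10. An electrophilic C2 aldehyde and a nucleophilic C5=C6 enol ether can therefore sit on one ring-B precursor without joining, because that would make a cyclobutane. The missing C3–C4 unit with its gem-dimethyl group is isobutene: its CH2 end is the nucleophile and its CMe2 end becomes the cation, which matches C2(+)/C5(−).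
3. Forward order: ring B first (2,6-dimethylphenol supplies C5–C10, C17, C20 and O9); then the quaternary C10; then ring A by the formal [4+2] annulation with isobutene; then ring-B adjustment by carbonyl chemistry; the side chain last.
4. Stereochemistry: C10 comes from a ligand-controlled decarboxylative allylation. The axial C19 and C20 methyl groups close the beta face of the trans-decalin, so the proton to C5, hydride to C2 and C6, and electrophilic oxygen to C7 all arrive from the alpha face. C2 is then inverted by a Mitsunobu acetate. The E C13=C14 bond comes with the enynol.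
5. Helpers removed later: the aldehyde oxygen at C2 (activator, carried on as a ketone); the C9 carbonyl (keeps C5 as the only enolisable ring-B position, later the triflate handle); the silyl groups.

Key step: step 6

Numbering: labdane numbers of the target are used throughout. Ring A = C1–C5 and C10; ring B = C5–C10; C17 on C8; C18/C19 on C4; C20 on C10; side chain C11–C16. Alpha is the face opposite to C20.

Assumption: (E)-3-methylpent-2-en-4-yn-1-ol, (R)-t-BuPHOX and 2-methylallylboronic acid pinacol ester are taken as commercial. The sense of induction in step 3 is assigned by analogy with enol carbonates of 2-methylcyclohexanone. Any shortfall in enantiomeric purity is expected to be removable by recrystallising a crystalline later intermediate.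

**Step 1**
Reactants: 1 2,6-dimethylphenol
Product: 2 4,4-dimethoxy-2,6-dimethylcyclohexa-2,5-dien-1-one
Conditions: PhI(OAc)2 (2.1 equiv), MeOH, 0 °C to rt
Reagents that add atoms: methanol CO
Why: Two consecutive phenol oxidations by trivalent iodine in methanol (para-methoxylation, then oxidative dearomatisation to the p-quinone monoketal) are standard for phenols with a free para position, and the two ortho methyl groups block ortho attack.

**Step 2**
Reactants: 2 4,4-dimethoxy-2,6-dimethylcyclohexa-2,5-dien-1-one; 3 allyl chloroformate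
Product: 5 allyl 4,4-dimethoxy-2,6-dimethylcyclohexa-1,5-dien-1-yl carbonate, via lithium dienolate 4 (not isolated)
Conditions: LiBH(s-Bu)3 (1.05 equiv), THF, −78 °C; then 3, −78 to 0 °C; Et3N-deactivated silica
Reagents that add atoms: none
Why: Conjugate reduction by the bulky borohydride at a beta carbon that bears only hydrogen (the two enone halves are equivalent) gives the tetrasubstituted enolate regiospecifically, and O-acylation by the chloroformate traps it as the achiral enol carbonate before methanol can be lost with rearomatisation.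

**Step 3**
Reactants: 5 allyl 4,4-dimethoxy-2,6-dimethylcyclohexa-1,5-dien-1-yl carbonate
Product: 6 (S)-6-allyl-4,4-dimethoxy-2,6-dimethylcyclohex-2-en-1-one
Conditions: Pd2(dba)3 (2.5 mol %), (R)-t-BuPHOX (6 mol %), toluene, 25 °C
Reagents that add atoms: none
Why: In this decarboxylative asymmetric Tsuji–Trost allylation, ionisation and loss of CO2 give an allylpalladium dienolate that can be allylated only at C10, and the (R)-phosphinooxazoline ligand selects the enolate face that gives the (S) quaternary centre, which is C10 of the target.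

**Step 4**
Reactants: 6 (S)-6-allyl-4,4-dimethoxy-2,6-dimethylcyclohex-2-en-1-one
Product: 8 (S)-2-(1,3-dimethyl-2,5-dioxocyclohex-3-en-1-yl)acetaldehyde, via ketal aldehyde 7 (not isolated)
Conditions: O3, CH2Cl2, −78 °C; Me2S; then 1 M HCl, THF, 0 °C
Reagents that add atoms: ozone [O-][O+]=O; water O
Why: In the ozonolysis with reductive work-up, ozone takes the electron-rich monosubstituted alkene far faster than the enone double bond, and the allylic dimethyl ketal is hydrolysed by mild acid in the same flask.

**Step 5**
Reactants: 8 (S)-2-(1,3-dimethyl-2,5-dioxocyclohex-3-en-1-yl)acetaldehyde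
Product: 9 (S)-4-(tert-butyldimethylsilyloxy)-6-[2-(tert-butyldimethylsilyloxy)ethenyl]-2,6-dimethylcyclohexa-2,4-dien-1-one (E/Z mixture at the side-chain enol ether)
Conditions: t-BuMe2SiOTf (2.4 equiv), Et3N (3.5 equiv), CH2Cl2, −78 to 0 °C
Reagents that add atoms: tert-butyldimethylsilyl trifluoromethanesulfonate CC(C)(C)[Si](C)(C)OS(=O)(=O)C(F)(F)F
Why: Soft enolisation (silyl triflate and amine) silylates the aldehyde and the only enolisable ring position, C5 (C9 has no alpha hydrogen and C7 is sp2), as is known for 2,6,6-trimethylcyclohex-2-ene-1,4-dione.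

**Step 6**
Reactants: 9 (S)-4-(tert-butyldimethylsilyloxy)-6-[2-(tert-butyldimethylsilyloxy)ethenyl]-2,6-dimethylcyclohexa-2,4-dien-1-one; 10 isobutene
Product: 14 cis-fused 7-hydroxy-2,5,5,8a-tetramethyl-4a,5,6,7,8,8a-hexahydronaphthalene-1,4-dione (2-hydroxy-6,9-dioxo-7-ene; 5-beta-H; 10-beta-Me; both C2 epimers), via free aldehyde 11 (not isolated), via titanium chloroalkoxide 12 (not isolated), via titanium alkoxide 13 (not isolated)
Conditions: HCl (1.0 equiv, 1 M in Et2O), CH2Cl2 (5 mM), −78 °C; then 10 (20 equiv, 0.1 M), 2,6-di-tert-butylpyridine (0.2 equiv), TiCl4 (2.2 equiv), −78 to −40 °C; aq NaHCO3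
Reagents that add atoms: none
Why: Proposed new method: HCl protodesilylates only the electron-rich side-chain enol ether of 9 (the C5=C6 enol ether is deactivated by conjugation with C7=C8–C9=O) and so frees aldehyde 11 under anhydrous conditions; TiCl4 activates the aldehyde, the CH2 end of isobutene attacks C2 (C2–C3 bond), and the tertiary C4 cation, buffered as chloride 12, is captured by C5 of the silyl dienol ether (C4–C5 bond) with loss of t-BuMe2SiCl. The closest known reaction types are the TiCl4-mediated chloro-Prins addition of aldehydes to 1,1-disubstituted alkenes, the Lewis-acid alpha-tert-alkylation of silyl enol ethers with tertiary chlorides, and the end-capping of living polyisobutene by silyl enol ethers; joining them into a formal [4+2] annulation of a 1,4-dipole with a simple alkene is what is new. Ring A closes in a 6-(enolexo) mode, exo to C5=C6, through a chair in which C4 approaches C5 perpendicular to ring B. C5 is controlled by the tether: C1 stands on the alpha face of C10, so C4 can only bond to the alpha face and the decalin forms cis-fused (5-beta-H), which step 8 corrects; C2 is set in the intermolecular event without reliable control and is erased in step 7; C4 is not stereogenic. The step needs C2 to react with isobutene rather than with C5, which the 1,4-relation across quaternary C10 secures because direct union would be a cyclobutane. It also needs C2 to avoid a second molecule and needs only one insertion; high dilution, the neopentyl shielding of C2 and C5, and intramolecular capture at an isobutene concentration of only 0.1 M should favour both over dimerisation and chain growth.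

**Step 7**
Reactants: 14 cis-fused 2-hydroxy-6,9-dioxo-7-ene decalin
Product: 15 cis-fused 2,5,5,8a-tetramethyl-4a,5,8,8a-tetrahydronaphthalene-1,4,7(6H)-trione (2,6,9-trioxo-7-ene; 5-beta-H)
Conditions: Dess–Martin periodinane, CH2Cl2, 0 °C to rt
Reagents that add atoms: none
Why: Dess–Martin oxidation under neutral conditions merges both C2 epimers into one ketone and so removes the uncontrolled stereocentre without touching C5 or C10.

**Step 8**
Reactants: 15 cis-fused 2,6,9-trioxo-7-ene decalin
Product: 17 trans-fused 2,5,5,8a-tetramethyl-4a,5,8,8a-tetrahydronaphthalene-1,4,7(6H)-trione (2,6,9-trioxo-7-ene; 5-alpha-H), via bis(silyl enol ether) 16 (not isolated)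
Conditions: Me3SiOTf (3 equiv), Et3N (4 equiv), CH2Cl2, 0 °C to rt; then 0.5 M HCl, THF, −20 °C
Reagents that add atoms: none
Why: Soft enolisation makes C5 planar (the only enolisable ring-B position), and kinetic C-protonation of the silyl dienol ether should occur on the alpha face because the beta face of C5 is flanked by the axial methyl groups on C4 and C10, which gives the trans-decalin, while cold dilute acid avoids re-equilibration.

**Step 9**
Reactants: 17 trans-fused 2,6,9-trioxo-7-ene decalin
Product: 19 2-beta-hydroxy-6-oxo-8-en-9-yl trifluoromethanesulfonate of the 4,4,8,10-tetramethyl-trans-decalin (5-alpha-H), via dilithium alkoxide enolate 18 (not isolated)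
Conditions: LiBH(s-Bu)3 (2.1 equiv), THF, −78 °C; then N-(5-chloropyridin-2-yl)bis(trifluoromethanesulfonimide) (1.05 equiv), −78 to 0 °C; aq NH4Cl
Reagents that add atoms: N-(5-chloropyridin-2-yl)bis(trifluoromethanesulfonimide) O=S(=O)(N(c1ccc(Cl)cn1)S(=O)(=O)C(F)(F)F)C(F)(F)F
Why: In this reductive enolate triflation, hydride adds to C7, the unsubstituted alkene carbon, so only the C9 enolate forms and is trapped; the second hydride attacks the unhindered C2 ketone from the open alpha face (equatorial attack of a bulky borohydride) to give the axial 2-beta alcohol, and the shielded C6 ketone survives.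

**Step 10**
Reactants: 19 2-beta-hydroxy-6-oxo-8-en-9-yl triflate
Product: 20 2-alpha-acetoxy-6-oxo-8-en-9-yl triflate
Conditions: PPh3, DIAD, AcOH, toluene, 0 °C to rt
Reagents that add atoms: acetic acid CC(=O)O
Why: In the Mitsunobu reaction, SN2 displacement of the axial oxyphosphonium group by acetate from the open alpha face inverts C2 to the equatorial 2-alpha acetate and relieves two syn-axial methyl–oxygen contacts.

**Step 11**
Reactants: 20 2-alpha-acetoxy-6-oxo-8-en-9-yl triflate
Product: 22 2-alpha,7-alpha-diacetoxy-6-oxo-8-en-9-yl triflate, via potassium alkoxide 21 (not isolated)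
Conditions: KN(SiMe3)2 (1.05 equiv), THF, −78 °C; 2-(phenylsulfonyl)-3-phenyloxaziridine (1.2 equiv); then Ac2O (3 equiv), −78 to 0 °C
Reagents that add atoms: 2-(phenylsulfonyl)-3-phenyloxaziridine O=S(=O)(c1ccccc1)N1OC1c1ccccc1; acetic anhydride CC(=O)OC(C)=O
Why: Kinetic deprotonation takes the doubly activated C7–H rather than the buried C5–H, the dienolate is hydroxylated at its alpha carbon by the N-sulfonyloxaziridine (enolate hydroxylation) along the axial trajectory on the alpha face because C20 screens the beta face, and the alkoxide is acetylated in the same flask.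

**Step 12**
Reactants: 22 2-alpha,7-alpha-diacetoxy-6-oxo-8-en-9-yl triflate
Product: 23 2-alpha,7-alpha-diacetoxy-6-beta-hydroxy-8-en-9-yl triflate
Conditions: NaBH4, MeOH–CH2Cl2 (1:1), −20 °C
Reagents that add atoms: none
Why: In the borohydride reduction the beta face of C6 is closed by the syn-axial C19 and C20 methyl groups, so hydride enters from the alpha face and gives the axial 6-beta alcohol, which is trans-diaxial to the 7-alpha acetate so that acyl migration is impossible.

**Step 13**
Reactants: 23 2-alpha,7-alpha-diacetoxy-6-beta-hydroxy-8-en-9-yl triflate; 24 isovaleric anhydride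
Product: 25 2-alpha,7-alpha-diacetoxy-6-beta-(3-methylbutanoyloxy)-8-en-9-yl triflate
Conditions: 24 (5 equiv), DMAP (0.5 equiv), Et3N, toluene, 60 °C
Reagents that add atoms: none
Why: DMAP-catalysed acylation under forcing conditions esterifies the only free hydroxyl group, which is hindered but has no competitor.

**Step 14**
Reactants: 26 (E)-3-methylpent-2-en-4-yn-1-ol
Product: 27 (E)-tert-butyldimethyl[(3-methylpent-2-en-4-yn-1-yl)oxy]silane
Conditions: t-BuMe2SiCl, imidazole, DMF, rt
Reagents that add atoms: tert-butyldimethylsilyl chloride CC(C)(C)[Si](C)(C)Cl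
Why: This is a standard silylation of a primary allylic alcohol that leaves the E double bond untouched.

**Step 15**
Reactants: 27 (E)-silyl ether of the enynol
Product: 28 (E)-tert-butyldimethyl[(3-methylpenta-2,4-dien-1-yl)oxy]silane
Conditions: H2 (1 atm), Pd/CaCO3 poisoned with Pb(OAc)2, quinoline, hexane, rt
Reagents that add atoms: none
Why: Lindlar semihydrogenation stops at the alkene for a terminal alkyne and leaves the trisubstituted E alkene unchanged.

**Step 16**
Reactants: 28 (E)-silyloxy diene; 25 triester enol triflate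
Product: 30 15-O-tert-butyldimethylsilyl ether of the target, via alkylborane 29 (not isolated)
Conditions: 9-BBN-H (1.1 equiv), THF, 0 °C to rt; then 25, PdCl2(dppf) (10 mol %), AsPh3, K3PO4 (3 equiv), DMF–H2O, rt to 40 °C
Reagents that add atoms: none
Why: 9-BBN-H adds to the monosubstituted vinyl group with boron on the terminal carbon (C11), and B-alkyl Suzuki–Miyaura coupling (oxidative addition of zerovalent palladium into the C9–O bond) joins C9–C11 without touching a stereocentre, while the allylic acetate on the hindered tetrasubstituted alkene should ionise only slowly.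

**Step 17**
Reactants: 30 15-O-silyl ether of the target
Product: 31 CNP0257091.1 (2-alpha,7-alpha-diacetoxy-6-beta-isovaleroyloxylabda-8,13E-dien-15-ol)
Conditions: HF·pyridine, pyridine, THF, 0 °C
Reagents that add atoms: none
Why: Fluoride-driven desilylation in a buffered medium frees the primary allylic alcohol and leaves the three esters in place.

**Compound list**

1 | 2,6-dimethylphenol | Cc1cccc(C)c1O | starting material
2 | 4,4-dimethoxy-2,6-dimethylcyclohexa-2,5-dien-1-one | COC1(OC)C=C(C)C(=O)C(C)=C1 | intermediate
3 | allyl chloroformate | C=CCOC(=O)Cl | starting material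
4 | lithium 4,4-dimethoxy-2,6-dimethylcyclohexa-1,5-dien-1-olate | [Li+].COC1(OC)CC(C)=C([O-])C(C)=C1 | intermediate
5 | allyl 4,4-dimethoxy-2,6-dimethylcyclohexa-1,5-dien-1-yl carbonate | C=CCOC(=O)OC1=C(C)CC(OC)(OC)C=C1C | intermediate
6 | (S)-6-allyl-4,4-dimethoxy-2,6-dimethylcyclohex-2-en-1-one | C=CC[C@@]1(C)CC(OC)(OC)C=C(C)C1=O | intermediate
7 | (S)-2-(5,5-dimethoxy-1,3-dimethyl-2-oxocyclohex-3-en-1-yl)acetaldehyde | O=CC[C@@]1(C)CC(OC)(OC)C=C(C)C1=O | intermediate
8 | (S)-2-(1,3-dimethyl-2,5-dioxocyclohex-3-en-1-yl)acetaldehyde | O=CC[C@@]1(C)CC(=O)C=C(C)C1=O | intermediate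
9 | (S)-4-(tert-butyldimethylsilyloxy)-6-[2-(tert-butyldimethylsilyloxy)ethenyl]-2,6-dimethylcyclohexa-2,4-dien-1-one (E/Z mixture) | CC(C)(C)[Si](C)(C)OC=C[C@@]1(C)C=C(O[Si](C)(C)C(C)(C)C)C=C(C)C1=O | intermediate
10 | isobutene | C=C(C)C | starting material
11 | (S)-2-[5-(tert-butyldimethylsilyloxy)-1,3-dimethyl-2-oxocyclohexa-3,5-dien-1-yl]acetaldehyde | O=CC[C@@]1(C)C=C(O[Si](C)(C)C(C)(C)C)C=C(C)C1=O | intermediate
12 | trichlorotitanium 4-chloro-1-[(S)-5-(tert-butyldimethylsilyloxy)-1,3-dimethyl-2-oxocyclohexa-3,5-dien-1-yl]-4-methylpentan-2-olate (both C2 epimers) | Cl[Ti](Cl)(Cl)OC(CC(C)(C)Cl)C[C@@]1(C)C=C(O[Si](C)(C)C(C)(C)C)C=C(C)C1=O | intermediate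
13 | trichlorotitanium alkoxide of 14 | Cl[Ti](Cl)(Cl)OC1CC(C)(C)[C@H]2C(=O)C=C(C)C(=O)[C@@]2(C)C1 | intermediate
14 | cis-fused 2-hydroxy-6,9-dioxo-7-ene decalin (5-beta-H, both C2 epimers) | OC1CC(C)(C)[C@H]2C(=O)C=C(C)C(=O)[C@@]2(C)C1 | intermediate
15 | cis-fused 2,6,9-trioxo-7-ene decalin (5-beta-H) | O=C1CC(C)(C)[C@H]2C(=O)C=C(C)C(=O)[C@@]2(C)C1 | intermediate
16 | 2,6-bis(trimethylsilyloxy)-2,5,7-trien-9-one (C5 planar) | C[Si](C)(C)OC1=CC(C)(C)C2=C(O[Si](C)(C)C)C=C(C)C(=O)[C@@]2(C)C1 | intermediate
17 | trans-fused 2,6,9-trioxo-7-ene decalin (5-alpha-H) | O=C1CC(C)(C)[C@@H]2C(=O)C=C(C)C(=O)[C@@]2(C)C1 | intermediate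
18 | dilithium 2-beta-alkoxide 8-en-9-olate of the 6-ketone | [Li+].[Li+].[O-][C@@H]1CC(C)(C)[C@@H]2C(=O)CC(C)=C([O-])[C@@]2(C)C1 | intermediate
19 | 2-beta-hydroxy-6-oxo-8-en-9-yl triflate | O[C@@H]1CC(C)(C)[C@@H]2C(=O)CC(C)=C(OS(=O)(=O)C(F)(F)F)[C@@]2(C)C1 | intermediate
20 | 2-alpha-acetoxy-6-oxo-8-en-9-yl triflate | CC(=O)O[C@H]1CC(C)(C)[C@@H]2C(=O)CC(C)=C(OS(=O)(=O)C(F)(F)F)[C@@]2(C)C1 | intermediate
21 | potassium 7-alpha-alkoxide of the 2-alpha-acetoxy-6-ketone | [K+].CC(=O)O[C@H]1CC(C)(C)[C@@H]2C(=O)[C@@H]([O-])C(C)=C(OS(=O)(=O)C(F)(F)F)[C@@]2(C)C1 | intermediate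
22 | 2-alpha,7-alpha-diacetoxy-6-oxo-8-en-9-yl triflate | CC(=O)O[C@H]1CC(C)(C)[C@@H]2C(=O)[C@@H](OC(C)=O)C(C)=C(OS(=O)(=O)C(F)(F)F)[C@@]2(C)C1 | intermediate
23 | 2-alpha,7-alpha-diacetoxy-6-beta-hydroxy-8-en-9-yl triflate | CC(=O)O[C@H]1CC(C)(C)[C@@H]2[C@H](O)[C@@H](OC(C)=O)C(C)=C(OS(=O)(=O)C(F)(F)F)[C@@]2(C)C1 | intermediate
24 | isovaleric anhydride | CC(C)CC(=O)OC(=O)CC(C)C | starting material
25 | 2-alpha,7-alpha-diacetoxy-6-beta-(3-methylbutanoyloxy)-8-en-9-yl triflate | CC(=O)O[C@H]1CC(C)(C)[C@@H]2[C@H](OC(=O)CC(C)C)[C@@H](OC(C)=O)C(C)=C(OS(=O)(=O)C(F)(F)F)[C@@]2(C)C1 | intermediate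
26 | (E)-3-methylpent-2-en-4-yn-1-ol | C#C/C(C)=C/CO | starting material
27 | (E)-tert-butyldimethyl[(3-methylpent-2-en-4-yn-1-yl)oxy]silane | C#C/C(C)=C/CO[Si](C)(C)C(C)(C)C | intermediate
28 | (E)-tert-butyldimethyl[(3-methylpenta-2,4-dien-1-yl)oxy]silane | C=C/C(C)=C/CO[Si](C)(C)C(C)(C)C | intermediate
29 | (E)-9-[5-(tert-butyldimethylsilyloxy)-3-methylpent-3-en-1-yl]-9-borabicyclo[3.3.1]nonane | C1CCC2CCCC1B2CC/C(C)=C/CO[Si](C)(C)C(C)(C)C | intermediate
30 | 15-O-tert-butyldimethylsilyl ether of the target | CC(=O)O[C@H]1CC(C)(C)[C@@H]2[C@H](OC(=O)CC(C)C)[C@@H](OC(C)=O)C(C)=C(CC/C(C)=C/CO[Si](C)(C)C(C)(C)C)[C@@]2(C)C1 | intermediate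
31 | CNP0257091.1 | CC(=O)O[C@H]1CC(C)(C)[C@@H]2[C@H](OC(=O)CC(C)C)[C@@H](OC(C)=O)C(C)=C(CC/C(C)=C/CO)[C@@]2(C)C1 | target

**Step count**

Total step count: 17. Longest linear sequence: 15 (steps 1–13, 16, 17).

**Steps most likely to fail**

Step 6 (the labelled step). What may go wrong:
- chain growth of isobutene at the C4 cation;
- aldol-type coupling between two molecules;
- proton loss from the C4 cation;
- premature protodesilylation of the ring enol ether.

The fallback uses known reactions only; it sets out from 8 and returns at 14. Aldehyde-selective allylboration of 8 with 2-methylallylboronic acid pinacol ester (CH2Cl2, rt) should give the homoallylic alcohol F1. Markovnikov hydrochlorination of its 1,1-disubstituted alkene (HCl, CH2Cl2, 0 °C) should give the chloro alcohol F2. t-BuMe2SiOTf and Et3N should give the doubly silylated tertiary chloride F3. TiCl4 (CH2Cl2, −40 °C), an intramolecular alpha-tert-alkylation of a silyl enol ether, should close ring A to the cis-fused silyl ether F4. Aqueous HF in MeCN then frees 14. C2–C3 and C4–C5 are made in separate flasks in this variant.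

Step 8. What may go wrong:
- sluggish enolisation at the buried C5–H;
- competing deprotonation at C17;
- protonation without facial preference;
- re-equilibration of the ring fusion.

The fallback sets out from 15 and returns at 20, so it also bypasses steps 9 and 10. The conditions of step 9 are applied to the still cis-fused trione. Hydride should then reach the C2 ketone from the convex face, which lies away from ring B. That gives the cis-fused 2-alpha-hydroxy enol triflate F5. Base equilibration (DBU, toluene, rt) should then move C5 to the trans-fused 2-alpha-hydroxy enol triflate F6. Trans should be favoured at this stage for two reasons: the 2-alpha hydroxyl becomes equatorial, and C4 leaves the axial position next to the new C7 methylene. Acetylation (Ac2O, pyridine) gives 20.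

Step 10. What may go wrong: elimination of the strained axial oxyphosphonium group instead of substitution. The fallback sets out from 19 and returns at 23. Deliberate anti-elimination (POCl3, pyridine) should give the 2-ene F7. The position of the new double bond is of no consequence, since C1 and C3 are both neopentyl and boron will go to C2. Enolate hydroxylation as in step 11, without the anhydride, should give the 7-alpha-hydroxy ketone F8. Excess BH3·THF followed by NaBO3 should hydroborate ring A from the alpha face at C2. It should also reduce C6 from the alpha face, with delivery from the 7-alpha borate, to give the 2-alpha,6-beta,7-alpha-triol F9. Ac2O and pyridine at rt should acetylate the equatorial C2 and the allylic C7 hydroxyl groups and leave the hindered 6-beta hydroxyl free, which is 23.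

**Further compounds**

F1 | step 6 | (S)-6-(2-hydroxy-4-methylpent-4-en-1-yl)-2,6-dimethylcyclohex-2-ene-1,4-dione (both carbinol epimers) | C=C(C)CC(O)C[C@@]1(C)CC(=O)C=C(C)C1=O
F2 | step 6 | (S)-6-(4-chloro-2-hydroxy-4-methylpentyl)-2,6-dimethylcyclohex-2-ene-1,4-dione | CC(C)(Cl)CC(O)C[C@@]1(C)CC(=O)C=C(C)C1=O
F3 | step 6 | (S)-4-(tert-butyldimethylsilyloxy)-6-[2-(tert-butyldimethylsilyloxy)-4-chloro-4-methylpentyl]-2,6-dimethylcyclohexa-2,4-dien-1-one | CC(C)(Cl)CC(O[Si](C)(C)C(C)(C)C)C[C@@]1(C)C=C(O[Si](C)(C)C(C)(C)C)C=C(C)C1=O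
F4 | step 6 | tert-butyldimethylsilyl ether of 14 | CC(C)(C)[Si](C)(C)OC1CC(C)(C)[C@H]2C(=O)C=C(C)C(=O)[C@@]2(C)C1
F5 | step 8 | cis-fused 2-alpha-hydroxy-6-oxo-8-en-9-yl triflate (5-beta-H) | O[C@H]1CC(C)(C)[C@H]2C(=O)CC(C)=C(OS(=O)(=O)C(F)(F)F)[C@@]2(C)C1
F6 | step 8 | trans-fused 2-alpha-hydroxy-6-oxo-8-en-9-yl triflate (5-alpha-H) | O[C@H]1CC(C)(C)[C@@H]2C(=O)CC(C)=C(OS(=O)(=O)C(F)(F)F)[C@@]2(C)C1
F7 | step 10 | 6-oxo-2,8-dien-9-yl triflate | C1=CC(C)(C)[C@@H]2C(=O)CC(C)=C(OS(=O)(=O)C(F)(F)F)[C@@]2(C)C1
F8 | step 10 | 7-alpha-hydroxy-6-oxo-2,8-dien-9-yl triflate | C1=CC(C)(C)[C@@H]2C(=O)[C@@H](O)C(C)=C(OS(=O)(=O)C(F)(F)F)[C@@]2(C)C1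
F9 | step 10 | 2-alpha,6-beta,7-alpha-trihydroxy-8-en-9-yl triflate | O[C@H]1CC(C)(C)[C@@H]2[C@H](O)[C@@H](O)C(C)=C(OS(=O)(=O)C(F)(F)F)[C@@]2(C)C1
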